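**Retrosynthetic overview**
1. Target ⇐ desilylation of its 12-O-SiMe3 ether; the exocyclic C7=C8 (7Z) olefin ⇐ acetylation/E1cB dehydration of a β-hydroxy ketone (prostanoid numbering: C1 = ester carbon, C8–C12 = ring, C13–C20 = octenyl chain).
2. Key C7–C8 bond ⇐ intermolecular aldol addition of the C8 lithium enolate of a silyl-protected (S)-2-chloro-4-hydroxy-4-[(Z)-oct-2-enyl]cyclopentenone to the C1–C7 aldehyde methyl (5S,6R)-5,6-diacetoxy-7-oxoheptanoate.
3. Ring fragment ⇐ (R)-4-silyloxycyclopentenone: anti 1,2-propargylation (sets C12), acetylide pentylation, Lindlar reduction, desilylation/allylic oxidation (1,3-carbonyl transposition), epoxidation then HCl (2-chloroenone), O-silylation.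
4. Aldehyde ⇐ L-threitol acetonide (C4–C7, both stereocentres from L-tartaric acid): monobenzylation, oxidation, methylenation, acetonide-to-diacetate exchange, cross-metathesis with methyl but-3-enoate (C1–C3), hydrogenation, debenzylation, oxidation.
5. Rings: the single carbocycle is bought as the cyclopentenone and only refunctionalised; no ring is formed in the route.

Assumption: "7Z" is read from the SMILES (C6 cis to the C9 carbonyl; 5S,6S,12R,14Z), and (R)-4-(tert-butyldimethylsilyloxy)cyclopent-2-enone and 2,3-O-isopropylidene-L-threitol are taken as purchasable.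

**Ring fragment**

Step 1
Reactants: 1 (R)-4-[(tert-butyldimethylsilyl)oxy]cyclopent-2-en-1-one
Product: 2 (1S,4R)-4-[(tert-butyldimethylsilyl)oxy]-1-(prop-2-yn-1-yl)cyclopent-2-en-1-ol
Conditions: HC≡CCH2Br, Mg, HgCl2 (1 mol %), Et2O, 0 °C (gives CH2=C=CHMgBr); then 1, Et2O, −78 °C; aq NH4Cl
Reagents that add atoms: propargyl bromide (3-bromoprop-1-yne), C#CCBr
Why: Grignard 1,2-addition (carbonyl propargylation by SE2′ reaction of the allenyl Grignard reagent) gives the homopropargylic tertiary alcohol, and attack on the ketone face anti to the C4 silyloxy group sets the new carbinol centre (the future C12) as 1S, the minor cis adduct being removed by chromatography so that it cannot become the enantiomer later.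

Step 2
Reactants: 2 (1S,4R)-4-[(tert-butyldimethylsilyl)oxy]-1-(prop-2-yn-1-yl)cyclopent-2-en-1-ol
Product: 4 (1S,4R)-4-[(tert-butyldimethylsilyl)oxy]-1-(oct-2-yn-1-yl)cyclopent-2-en-1-ol, via dilithio alkoxide acetylide 3 (not isolated)
Conditions: n-BuLi (2.2 equiv), THF, −78 → −20 °C; 1-iodopentane, DMPU, −20 °C → rt; H2O
Reagents that add atoms: 1-iodopentane, CCCCCI
Why: double deprotonation gives an O,C-dianion whose acetylide carbon is far more nucleophilic than the hindered tertiary lithium alkoxide, so SN2 alkylation of the primary iodide (acetylide alkylation) occurs on carbon only and no stereocentre is touched.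

Step 3
Reactants: 4 (1S,4R)-4-[(tert-butyldimethylsilyl)oxy]-1-(oct-2-yn-1-yl)cyclopent-2-en-1-ol
Product: 5 (1S,4R)-4-[(tert-butyldimethylsilyl)oxy]-1-[(2Z)-oct-2-en-1-yl]cyclopent-2-en-1-ol
Conditions: H2 (1 atm), 5% Pd/CaCO3 poisoned with Pb(OAc)2 (Lindlar catalyst), quinoline, EtOAc, rt
Reagents that add atoms: none
Why: Lindlar semihydrogenation adds H2 syn across the alkyne to give the 14Z olefin, and the poisoned catalyst leaves the ring olefin and the allylic C–O bonds untouched.

Step 4
Reactants: 5 (1S,4R)-4-[(tert-butyldimethylsilyl)oxy]-1-[(2Z)-oct-2-en-1-yl]cyclopent-2-en-1-ol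
Product: 6 (1S,4R)-1-[(2Z)-oct-2-en-1-yl]cyclopent-2-ene-1,4-diol
Conditions: Bu4NF, THF, 0 °C → rt
Reagents that add atoms: none
Why: fluoride-mediated desilylation frees the secondary allylic alcohol under non-acidic conditions that cannot ionise the tertiary allylic alcohol.

Step 5
Reactants: 6 (1S,4R)-1-[(2Z)-oct-2-en-1-yl]cyclopent-2-ene-1,4-diol
Product: 7 (4S)-4-hydroxy-4-[(2Z)-oct-2-en-1-yl]cyclopent-2-en-1-one
Conditions: activated MnO2 (15 equiv), CH2Cl2, rt
Reagents that add atoms: none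
Why: chemoselective MnO2 allylic oxidation of the secondary alcohol (the tertiary one cannot be oxidised) completes a 1,3-carbonyl transposition, erasing the original carbinol centre and leaving the chirality solely at the quaternary carbon fixed in step 1.

Step 6
Reactants: 7 (4S)-4-hydroxy-4-[(2Z)-oct-2-en-1-yl]cyclopent-2-en-1-one
Product: 8 (4S)-4-hydroxy-4-[(2Z)-oct-2-en-1-yl]-6-oxabicyclo[3.1.0]hexan-2-one (2,3-epoxy ketone; both epoxide faces)
Conditions: 30% aq H2O2, NaOH (0.2 equiv), MeOH, −10 → 0 °C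
Reagents that add atoms: hydrogen peroxide, OO
Why: Weitz–Scheffer nucleophilic epoxidation attacks only the electron-poor enone olefin and not the isolated Z-olefin, and the two new epoxide centres need no control because both are destroyed in step 7.

Step 7
Reactants: 8 (4S)-4-hydroxy-4-[(2Z)-oct-2-en-1-yl]-6-oxabicyclo[3.1.0]hexan-2-one
Product: 10 (4S)-2-chloro-4-hydroxy-4-[(2Z)-oct-2-en-1-yl]cyclopent-2-en-1-one, via chlorohydrin 9 (not isolated)
Conditions: HCl (4 M in 1,4-dioxane), CHCl3, 0 °C → rt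
Reagents that add atoms: hydrogen chloride, Cl
Why: chloride opens the protonated α,β-epoxy ketone by SN2 attack at the α-carbon (activated by the carbonyl and remote from the quaternary centre) and the α-chloro-β-hydroxy ketone dehydrates under the acid to the 2-chloroenone, while the tertiary alcohol survives because its ionisation would place a cation next to the electron-poor enone.

Step 8
Reactants: 10 (4S)-2-chloro-4-hydroxy-4-[(2Z)-oct-2-en-1-yl]cyclopent-2-en-1-one
Product: 11 (4S)-2-chloro-4-[(2Z)-oct-2-en-1-yl]-4-[(trimethylsilyl)oxy]cyclopent-2-en-1-one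
Conditions: 1-(trimethylsilyl)imidazole (1.5 equiv), CH2Cl2, rt
Reagents that add atoms: 1-(trimethylsilyl)imidazole, C[Si](C)(C)n1ccnc1
Why: neutral O-silylation by the strong silyl donor masks the hindered tertiary alcohol without any base that could enolise the ketone.

**Side-chain aldehyde**

Step 9
Reactants: 12 (4S,5S)-2,2-dimethyl-1,3-dioxolane-4,5-dimethanol (2,3-O-isopropylidene-L-threitol)
Product: 13 [(4S,5S)-5-[(benzyloxy)methyl]-2,2-dimethyl-1,3-dioxolan-4-yl]methanol
Conditions: NaH (1.0 equiv), THF/DMF, 0 °C; BnBr (1.0 equiv), Bu4NI (5 mol %), 0 °C → rt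
Reagents that add atoms: benzyl bromide, BrCc1ccccc1
Why: Williamson monobenzylation of the C2-symmetric diol (either hydroxyl gives the same product) differentiates the two termini, both stereocentres coming unchanged from L-tartaric acid.

Step 10
Reactants: 13 [(4S,5S)-5-[(benzyloxy)methyl]-2,2-dimethyl-1,3-dioxolan-4-yl]methanol
Product: 14 (4R,5S)-5-[(benzyloxy)methyl]-2,2-dimethyl-1,3-dioxolane-4-carbaldehyde
Conditions: (COCl)2, DMSO, CH2Cl2, −78 °C; Et3N, −78 → 0 °C
Reagents that add atoms: none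
Why: Swern oxidation gives the α-alkoxy aldehyde without over-oxidation, and the trans-dioxolane is the thermodynamically preferred isomer so the α-centre does not epimerise (the descriptor changes only through priorities).

Step 11
Reactants: 14 (4R,5S)-5-[(benzyloxy)methyl]-2,2-dimethyl-1,3-dioxolane-4-carbaldehyde
Product: 15 (4S,5S)-4-[(benzyloxy)methyl]-5-ethenyl-2,2-dimethyl-1,3-dioxolane
Conditions: Ph3PCH3Br, KN(SiMe3)2, THF, 0 °C; then 14, −78 °C → rt
Reagents that add atoms: methyltriphenylphosphonium bromide, C[P+](c1ccccc1)(c1ccccc1)c1ccccc1.[Br-]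
Why: Wittig methylenation converts the aldehyde into the terminal olefin needed for chain extension, and low-temperature addition to the stable trans-acetonide preserves the α-stereocentre.

Step 12
Reactants: 15 (4S,5S)-4-[(benzyloxy)methyl]-5-ethenyl-2,2-dimethyl-1,3-dioxolane
Product: 16 (2S,3S)-1-(benzyloxy)pent-4-ene-2,3-diol
Conditions: p-TsOH·H2O (0.2 equiv), MeOH, 40 °C
Reagents that add atoms: none
Why: acid-catalysed transacetalisation to methanol removes the acetonide before any ester is present, so the future C5 oxygen can never lactonise onto C1, and no stereocentre is affected.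

Step 13
Reactants: 16 (2S,3S)-1-(benzyloxy)pent-4-ene-2,3-diol
Product: 17 (2S,3S)-1-(benzyloxy)pent-4-ene-2,3-diyl diacetate
Conditions: Ac2O, pyridine, DMAP (cat.), CH2Cl2, 0 °C → rt
Reagents that add atoms: acetic anhydride, CC(=O)OC(C)=O
Why: DMAP-catalysed O-acylation installs the two acetates of the target (C5 and C6) with retention, since no C–O bond is broken.

Step 14
Reactants: 17 (2S,3S)-1-(benzyloxy)pent-4-ene-2,3-diyl diacetate; 18 methyl but-3-enoate
Product: 19 methyl (3E,5S,6S)-5,6-bis(acetyloxy)-7-(benzyloxy)hept-3-enoate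
Conditions: 18 (3 equiv), second-generation Grubbs catalyst RuCl2(=CHPh)(PCy3)(H2IMes) (5 mol %), 1,4-benzoquinone (10 mol %), CH2Cl2, 40 °C
Reagents that add atoms: none
Why: olefin cross-metathesis between the hindered allylic-acetate olefin (slow to homodimerise) and an excess of the unhindered butenoate appends C1–C3 with loss of ethene, the olefin geometry being irrelevant because the bond is hydrogenated next.

Step 15
Reactants: 19 methyl (3E,5S,6S)-5,6-bis(acetyloxy)-7-(benzyloxy)hept-3-enoate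
Product: 20 methyl (5S,6S)-5,6-bis(acetyloxy)-7-(benzyloxy)heptanoate
Conditions: H2 (1 atm), RhCl(PPh3)3 (5 mol %), PhMe/EtOH (1:1), rt
Reagents that add atoms: none
Why: homogeneous hydrogenation with Wilkinson's catalyst saturates the disubstituted olefin without hydrogenolysis of the allylic acetate or the benzyl ether.

Step 16
Reactants: 20 methyl (5S,6S)-5,6-bis(acetyloxy)-7-(benzyloxy)heptanoate
Product: 21 methyl (5S,6S)-5,6-bis(acetyloxy)-7-hydroxyheptanoate
Conditions: H2 (1 atm), Pd(OH)2/C, EtOAc, rt; used at once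
Reagents that add atoms: none
Why: neutral hydrogenolysis of the benzyl ether frees the primary alcohol without the acid or base that would trigger 1,2-acetyl migration.

Step 17
Reactants: 21 methyl (5S,6S)-5,6-bis(acetyloxy)-7-hydroxyheptanoate
Product: 22 methyl (5S,6R)-5,6-bis(acetyloxy)-7-oxoheptanoate
Conditions: Dess–Martin periodinane, CH2Cl2, 0 °C → rt; used crude at once
Reagents that add atoms: none
Why: Dess–Martin oxidation under non-basic conditions gives the α-acetoxy aldehyde without epimerisation at C6 or β-elimination of acetate (the C6 descriptor changes from S to R only because the priorities change).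

**Coupling and completion**

Step 18
Reactants: 11 (4S)-2-chloro-4-[(2Z)-oct-2-en-1-yl]-4-[(trimethylsilyl)oxy]cyclopent-2-en-1-one; 22 methyl (5S,6R)-5,6-bis(acetyloxy)-7-oxoheptanoate
Product: 24 methyl (5S,6S)-5,6-bis(acetyloxy)-7-[(5S)-3-chloro-5-[(2Z)-oct-2-en-1-yl]-2-oxo-5-[(trimethylsilyl)oxy]cyclopent-3-en-1-yl]-7-hydroxyheptanoate (C7/C8 epimers), via lithium enolate 23 (not isolated)
Conditions: LiN(iPr)2 (1.1 equiv), THF, −78 °C, 30 min; 22 (1.3 equiv), THF, −78 °C, 20 min; AcOH, −78 °C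
Reagents that add atoms: none
Why: kinetic deprotonation at the only enolisable position (C8) gives a cross-conjugated lithium enolate that cannot expel the silyloxy group (that would give an antiaromatic cyclopentadienone) and adds to the aldehyde far faster than to the acetates or ester in an intermolecular aldol addition forming C7–C8, the unselectively formed C7 and C8 centres both being removed in step 19.

Step 19
Reactants: 24 methyl (5S,6S)-5,6-bis(acetyloxy)-7-[(5S)-3-chloro-5-[(2Z)-oct-2-en-1-yl]-2-oxo-5-[(trimethylsilyl)oxy]cyclopent-3-en-1-yl]-7-hydroxyheptanoate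
Product: 26 methyl (5S,6S,7Z)-5,6-bis(acetyloxy)-7-[(5R)-3-chloro-5-[(2Z)-oct-2-en-1-yl]-2-oxo-5-[(trimethylsilyl)oxy]cyclopent-3-en-1-ylidene]heptanoate (12-O-trimethylsilyl-7Z-punaglandin 4), via aldol acetate 25 (not isolated)
Conditions: Ac2O (3 equiv), DMAP (4 equiv), CH2Cl2, 0 °C → rt; SiO2 chromatography separates 7Z from 7E
Reagents that add atoms: none
Why: acetylation of the aldol hydroxyl followed by DMAP-promoted E1cB β-elimination gives the cross-conjugated dienone as a separable 7Z/7E mixture, in which the 7Z isomer places the side chain away from the fully substituted silyloxy-bearing C12, and any earlier C6/C7 acetyl migration is corrected because both oxygens are acetylated before elimination.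

Step 20
Reactants: 26 methyl (5S,6S,7Z)-5,6-bis(acetyloxy)-7-[(5R)-3-chloro-5-[(2Z)-oct-2-en-1-yl]-2-oxo-5-[(trimethylsilyl)oxy]cyclopent-3-en-1-ylidene]heptanoate
Product: 27 methyl (5S,6S,7Z)-5,6-bis(acetyloxy)-7-[(5R)-3-chloro-5-hydroxy-5-[(2Z)-oct-2-en-1-yl]-2-oxocyclopent-3-en-1-ylidene]heptanoate (7Z-punaglandin 4)
Conditions: HF·pyridine, MeCN, 0 °C
Reagents that add atoms: none
Why: desilylation of the labile tertiary trimethylsilyl ether with HF is fast at 0 °C and leaves the acetates, the methyl ester, the vinyl chloride and the dienone geometry intact.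

**Compound list**
1 | (R)-4-[(tert-butyldimethylsilyl)oxy]cyclopent-2-en-1-one | O=C1C=C[C@H](O[Si](C)(C)C(C)(C)C)C1 | starting material
2 | (1S,4R)-4-[(tert-butyldimethylsilyl)oxy]-1-(prop-2-yn-1-yl)cyclopent-2-en-1-ol | C#CC[C@@]1(O)C=C[C@H](O[Si](C)(C)C(C)(C)C)C1 | intermediate
3 | dilithio alkoxide acetylide of 2 (not isolated) | [Li]C#CC[C@@]1(O[Li])C=C[C@H](O[Si](C)(C)C(C)(C)C)C1 | intermediate
4 | (1S,4R)-4-[(tert-butyldimethylsilyl)oxy]-1-(oct-2-yn-1-yl)cyclopent-2-en-1-ol | CCCCCC#CC[C@@]1(O)C=C[C@H](O[Si](C)(C)C(C)(C)C)C1 | intermediate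
5 | (1S,4R)-4-[(tert-butyldimethylsilyl)oxy]-1-[(2Z)-oct-2-en-1-yl]cyclopent-2-en-1-ol | CCCCC/C=C\C[C@@]1(O)C=C[C@H](O[Si](C)(C)C(C)(C)C)C1 | intermediate
6 | (1S,4R)-1-[(2Z)-oct-2-en-1-yl]cyclopent-2-ene-1,4-diol | CCCCC/C=C\C[C@@]1(O)C=C[C@H](O)C1 | intermediate
7 | (4S)-4-hydroxy-4-[(2Z)-oct-2-en-1-yl]cyclopent-2-en-1-one | CCCCC/C=C\C[C@@]1(O)C=CC(=O)C1 | intermediate
8 | (4S)-4-hydroxy-4-[(2Z)-oct-2-en-1-yl]-6-oxabicyclo[3.1.0]hexan-2-one (epoxide face not controlled) | CCCCC/C=C\C[C@@]1(O)C2OC2C(=O)C1 | intermediate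
9 | (4S)-2-chloro-3,4-dihydroxy-4-[(2Z)-oct-2-en-1-yl]cyclopentan-1-one (chlorohydrin, not isolated) | CCCCC/C=C\C[C@@]1(O)C(O)C(Cl)C(=O)C1 | intermediate
10 | (4S)-2-chloro-4-hydroxy-4-[(2Z)-oct-2-en-1-yl]cyclopent-2-en-1-one | CCCCC/C=C\C[C@@]1(O)C=C(Cl)C(=O)C1 | intermediate
11 | (4S)-2-chloro-4-[(2Z)-oct-2-en-1-yl]-4-[(trimethylsilyl)oxy]cyclopent-2-en-1-one | CCCCC/C=C\C[C@@]1(O[Si](C)(C)C)C=C(Cl)C(=O)C1 | intermediate
12 | (4S,5S)-2,2-dimethyl-1,3-dioxolane-4,5-dimethanol (2,3-O-isopropylidene-L-threitol) | OC[C@@H]1OC(C)(C)O[C@H]1CO | starting material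
13 | [(4S,5S)-5-[(benzyloxy)methyl]-2,2-dimethyl-1,3-dioxolan-4-yl]methanol | c1ccccc1COC[C@@H]2OC(C)(C)O[C@H]2CO | intermediate
14 | (4R,5S)-5-[(benzyloxy)methyl]-2,2-dimethyl-1,3-dioxolane-4-carbaldehyde | c1ccccc1COC[C@@H]2OC(C)(C)O[C@H]2C=O | intermediate
15 | (4S,5S)-4-[(benzyloxy)methyl]-5-ethenyl-2,2-dimethyl-1,3-dioxolane | c1ccccc1COC[C@@H]2OC(C)(C)O[C@H]2C=C | intermediate
16 | (2S,3S)-1-(benzyloxy)pent-4-ene-2,3-diol | c1ccccc1COC[C@H](O)[C@H](C=C)O | intermediate
17 | (2S,3S)-1-(benzyloxy)pent-4-ene-2,3-diyl diacetate | c1ccccc1COC[C@H](OC(C)=O)[C@H](C=C)OC(C)=O | intermediate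
18 | methyl but-3-enoate | C=CCC(=O)OC | starting material
19 | methyl (3E,5S,6S)-5,6-bis(acetyloxy)-7-(benzyloxy)hept-3-enoate | c1ccccc1COC[C@H](OC(C)=O)[C@H](/C=C/CC(=O)OC)OC(C)=O | intermediate
20 | methyl (5S,6S)-5,6-bis(acetyloxy)-7-(benzyloxy)heptanoate | c1ccccc1COC[C@H](OC(C)=O)[C@H](CCCC(=O)OC)OC(C)=O | intermediate
21 | methyl (5S,6S)-5,6-bis(acetyloxy)-7-hydroxyheptanoate | OC[C@H](OC(C)=O)[C@H](CCCC(=O)OC)OC(C)=O | intermediate
22 | methyl (5S,6R)-5,6-bis(acetyloxy)-7-oxoheptanoate | O=C[C@H](OC(C)=O)[C@H](CCCC(=O)OC)OC(C)=O | intermediate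
23 | C8 lithium enolate of 11 (not isolated) | CCCCC/C=C\C[C@@]1(O[Si](C)(C)C)C=C(Cl)C(O[Li])=C1 | intermediate
24 | methyl (5S,6S)-5,6-bis(acetyloxy)-7-[(5S)-3-chloro-5-[(2Z)-oct-2-en-1-yl]-2-oxo-5-[(trimethylsilyl)oxy]cyclopent-3-en-1-yl]-7-hydroxyheptanoate (C7/C8 epimer mixture) | CCCCC/C=C\C[C@@]1(O[Si](C)(C)C)C=C(Cl)C(=O)C1C(O)[C@H](OC(C)=O)[C@H](CCCC(=O)OC)OC(C)=O | intermediate
25 | C7 acetate of 24 (aldol acetate, not isolated) | CCCCC/C=C\C[C@@]1(O[Si](C)(C)C)C=C(Cl)C(=O)C1C(OC(C)=O)[C@H](OC(C)=O)[C@H](CCCC(=O)OC)OC(C)=O | intermediate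
26 | methyl (5S,6S,7Z)-5,6-bis(acetyloxy)-7-[(5R)-3-chloro-5-[(2Z)-oct-2-en-1-yl]-2-oxo-5-[(trimethylsilyl)oxy]cyclopent-3-en-1-ylidene]heptanoate (12-O-trimethylsilyl-7Z-punaglandin 4) | CCCCC/C=C\C[C@@]1(O[Si](C)(C)C)C=C(Cl)C(=O)/C1=C\[C@H](OC(C)=O)[C@H](CCCC(=O)OC)OC(C)=O | intermediate
27 | methyl (5S,6S,7Z)-5,6-bis(acetyloxy)-7-[(5R)-3-chloro-5-hydroxy-5-[(2Z)-oct-2-en-1-yl]-2-oxocyclopent-3-en-1-ylidene]heptanoate (7Z-punaglandin 4; 5S,6S,12R,14Z) | CCCCC/C=C\C[C@@]1(O)C=C(Cl)C(=O)/C1=C\[C@H](OC(C)=O)[C@H](CCCC(=O)OC)OC(C)=O | target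

**Totals and risks**

Total step count: 20. Longest linear sequence: 12 steps (steps 9–20, from 12); the ring branch is 11 steps (steps 1–8 and 18–20).

Most likely to fail:

Step 19 (elimination, olefin geometry). The E1cB elimination is not stereospecific and may favour the 7E isomer. Fallback: set out from 24 and run the same acetylation–elimination, but collect the geometric isomer 12-O-trimethylsilyl-(7E)-punaglandin 4 F1. Irradiate it (350 nm, Pyrex, degassed benzene, rt) until the photostationary E/Z mixture of the exocyclic enone is reached. Chromatography then gives the 7Z isomer, and recovered F1 is irradiated again. This changes stereoselective elimination into geometric isomerisation and comes back to the route at 26.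

Step 18 (aldol addition). The α,β-diacetoxy aldehyde 22 can enolise, lose acetate by β-elimination or transfer acetyl in the presence of a lithium enolate or alkoxide. Fallback: set out from 11 and convert it with Me3SiOTf/Et3N (CH2Cl2, 0 °C) into the silyl dienol ether (5S)-2-chloro-5-[(2Z)-oct-2-en-1-yl]-3,5-bis[(trimethylsilyl)oxy]cyclopenta-1,3-diene F2. Add this without purification to 22 under BF3·OEt2 (CH2Cl2, −78 °C) in a Mukaiyama aldol addition, which never exposes the aldehyde to base. Aqueous work-up comes back to the route at 24.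

Step 6 (nucleophilic epoxidation). The free β-hydroxy ketone 7 may undergo retro-aldol cleavage or elimination in alkaline peroxide. Fallback: set out from 6 and epoxidise the ring olefin before oxidation with t-BuOOH and VO(acac)2 (2 mol %, CH2Cl2, 0 °C → rt). The reaction is directed by the two allylic hydroxyls, and the homoallylic side-chain olefin reacts far more slowly. It gives (1R,2S,4R,5R)-2-[(2Z)-oct-2-en-1-yl]-6-oxabicyclo[3.1.0]hexane-2,4-diol F3 (oxirane oxygen cis to both hydroxyls). Oxidise its only secondary alcohol with Dess–Martin periodinane (CH2Cl2, rt), which comes back to the route at 8 as a single epoxide epimer.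

**Further compounds**
F1 | step 19 | 12-O-trimethylsilyl-(7E)-punaglandin 4 | CCCCC/C=C\C[C@@]1(O[Si](C)(C)C)C=C(Cl)C(=O)/C1=C/[C@H](OC(C)=O)[C@H](CCCC(=O)OC)OC(C)=O
F2 | step 18 | (5S)-2-chloro-5-[(2Z)-oct-2-en-1-yl]-3,5-bis[(trimethylsilyl)oxy]cyclopenta-1,3-diene | CCCCC/C=C\C[C@@]1(O[Si](C)(C)C)C=C(Cl)C(O[Si](C)(C)C)=C1
F3 | step 6 | (1R,2S,4R,5R)-2-[(2Z)-oct-2-en-1-yl]-6-oxabicyclo[3.1.0]hexane-2,4-diol | CCCCC/C=C\C[C@@]1(O)[C@@H]2O[C@@H]2[C@H](O)C1
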